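**Plan**

1. Retrosynthesis: the late adjustments (C8 acyl group, C14 acetal, C15 silyl ether) are cut first. Then the C6–C7 bond is cut together with the lactone C12–O6 bond, then C9–C10 (alkenylmagnesium + aldehyde), then C3–C4 (Negishi), C1=C10 (Wittig) and C7–C11 (Morita–Baylis–Hillman).
2. Enabling feature: C6–C7 is the bond shared by the ten-membered carbocycle and the γ-lactone. The array O6–C6–C7–C11(=C13)–C12(=O) is the adduct pattern of a 2-(methoxycarbonyl)allyl metal (C13–C11=C7) and an aldehyde (C6). Both ring alkenes (C1=C10, C4=C5) are cis within the ring and pre-fold the chain.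
3. Forward: fragment 1 (C1–C6, C10, C14, C15; from 2-butyne-1,4-diol) and fragment 2 (C7–C9, C11–C13; from dimethyl L-tartrate) are joined at C9–C10 to a linear C6→C13 chain. One CrCl2-mediated step then closes the carbocycle and, in the same flask, the lactone; three steps finish the route.
4. Stereochemistry: C8 comes from L-tartaric acid; C9 from a chelation-controlled addition (8,9-syn); C6 and C7 from the key step (chair transition state, C8 control); the acyl centre from (S)-2-methylbutanoic acid. Alkene geometries come from trans-hydroalumination/iodination (C4=C5) and α-iodination of an E-enal (C1=C10).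

Key step: step 21

Remark: locants C1–C15 are the germacrane numbers of the target (lactone C12(=O)–O–C6, ring fusion C6/C7, methylene C11=C13, formyl C14 on C10, hydroxymethyl C15 on C4) and are kept for all open-chain intermediates. The Morita–Baylis–Hillman centre C7 is assumed to be carried as an epimer mixture until it becomes sp2 in step 20.

**Fragment 1 (steps 1–8)**

Step 1
Reactants: 1 2-butyne-1,4-diol
Product: 2 4-(tert-butyldiphenylsilyloxy)but-2-yn-1-ol
Conditions: NaH (1.0 equiv), THF, 0 °C to rt; TBDPSCl (1.0 equiv)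
Reagents that add atoms: tert-butyldiphenylsilyl chloride CC(C)(C)[Si](Cl)(c1ccccc1)c1ccccc1
Why: Monosilylation of a symmetrical diol through its sparingly soluble monosodium alkoxide (O-silylation) should stop cleanly at the mono-ether.

Step 2
Reactants: 2 4-(tert-butyldiphenylsilyloxy)but-2-yn-1-ol
Product: 4 (Z)-4-(tert-butyldiphenylsilyloxy)-3-iodobut-2-en-1-ol, via cyclic alkenylalanate 3 (not isolated)
Conditions: NaAlH2(OCH2CH2OMe)2, THF, 0 °C to rt; then I2, THF, −78 °C
Reagents that add atoms: iodine II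
Why: Hydroxyl-directed trans-hydroalumination of the propargylic alcohol places aluminium on the distal carbon in a five-membered chelate, and iodinolysis with retention gives the (Z)-iodide, which fixes the C4=C5 geometry (C6 cis to the position that will carry C3).

Step 3
Reactants: 4 (Z)-4-(tert-butyldiphenylsilyloxy)-3-iodobut-2-en-1-ol
Product: 5 (Z)-1-(tert-butyldimethylsilyloxy)-4-(tert-butyldiphenylsilyloxy)-3-iodobut-2-ene
Conditions: TBSCl, imidazole, DMF, 0 °C to rt
Reagents that add atoms: tert-butyldimethylsilyl chloride CC(C)(C)[Si](C)(C)Cl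
Why: Standard imidazole-mediated O-silylation gives the C6 oxygen a silyl group that can later be removed in the presence of the C15 TBDPS ether.

Step 4
Reactants: 5 (Z)-1-(tert-butyldimethylsilyloxy)-4-(tert-butyldiphenylsilyloxy)-3-iodobut-2-ene
Product: 6 ethyl (E)-6-(tert-butyldimethylsilyloxy)-4-[(tert-butyldiphenylsilyloxy)methyl]hex-4-enoate
Conditions: BrZnCH2CH2CO2Et (0.5 M in THF), Pd(PPh3)4 (5 mol %), THF, 50 °C
Reagents that add atoms: (3-ethoxy-3-oxopropyl)zinc bromide CCOC(=O)CC[Zn]Br
Why: Negishi sp2–sp3 cross-coupling proceeds with retention at the alkenyl carbon, so the new C3–C2–C1 arm ends up cis to C6 as the ring requires.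

Step 5
Reactants: 6 ethyl (E)-6-(tert-butyldimethylsilyloxy)-4-[(tert-butyldiphenylsilyloxy)methyl]hex-4-enoate
Product: 7 (E)-6-(tert-butyldimethylsilyloxy)-4-[(tert-butyldiphenylsilyloxy)methyl]hex-4-enal
Conditions: i-Bu2AlH (1.05 equiv), CH2Cl2, −78 °C
Reagents that add atoms: none
Why: Partial ester reduction with i-Bu2AlH stops at the aldehyde (C1) because the tetrahedral aluminium hemiacetal is stable at −78 °C.

Step 6
Reactants: 7 (E)-6-(tert-butyldimethylsilyloxy)-4-[(tert-butyldiphenylsilyloxy)methyl]hex-4-enal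
Product: 8 (2E,6E)-8-(tert-butyldimethylsilyloxy)-6-[(tert-butyldiphenylsilyloxy)methyl]octa-2,6-dienal
Conditions: Ph3P=CHCHO, toluene, 80 °C
Reagents that add atoms: (triphenylphosphoranylidene)acetaldehyde O=CC=P(c1ccccc1)(c1ccccc1)c1ccccc1
Why: Wittig olefination with the stabilised formylmethylene ylide adds C10 and C14 as an E-enal.

Step 7
Reactants: 8 (2E,6E)-8-(tert-butyldimethylsilyloxy)-6-[(tert-butyldiphenylsilyloxy)methyl]octa-2,6-dienal
Product: 9 (2Z,6E)-8-(tert-butyldimethylsilyloxy)-6-[(tert-butyldiphenylsilyloxy)methyl]-2-iodoocta-2,6-dienal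
Conditions: I2, K2CO3, DMAP (cat.), THF/H2O, rt
Reagents that add atoms: iodine II
Why: Baylis–Hillman-type α-iodination (DMAP conjugate addition, enolate iodination, elimination) should give the α-iodoenal with the formyl group trans to C2, which is the C1=C10 geometry of the target.

Step 8
Reactants: 9 (2Z,6E)-8-(tert-butyldimethylsilyloxy)-6-[(tert-butyldiphenylsilyloxy)methyl]-2-iodoocta-2,6-dienal
Product: 10 2-[(1Z,5E)-7-(tert-butyldimethylsilyloxy)-5-[(tert-butyldiphenylsilyloxy)methyl]-1-iodohepta-1,5-dien-1-yl]-1,3-dioxolane (fragment 1)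
Conditions: Me3SiOCH2CH2OSiMe3, TMSOTf (cat.), CH2Cl2, −78 to −20 °C
Reagents that add atoms: 1,2-bis(trimethylsilyloxy)ethane C[Si](C)(C)OCCO[Si](C)(C)C
Why: Noyori acetalisation masks C14 at the aldehyde oxidation level under aprotic conditions that spare the silyl ethers and do not move the double bond.

**Fragment 2 (steps 9–15)**

Step 9
Reactants: 11 dimethyl L-tartrate
Product: 12 dimethyl (4R,5R)-2-(4-methoxyphenyl)-1,3-dioxolane-4,5-dicarboxylate
Conditions: 4-methoxybenzaldehyde dimethyl acetal, TsOH·H2O (cat.), toluene, 90 °C, removal of MeOH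
Reagents that add atoms: 4-methoxybenzaldehyde dimethyl acetal COc1ccc(C(OC)OC)cc1
Why: Acid-catalysed transacetalisation is driven by removal of methanol and leaves the two tartrate centres untouched.

Step 10
Reactants: 12 dimethyl (4R,5R)-2-(4-methoxyphenyl)-1,3-dioxolane-4,5-dicarboxylate
Product: 13 (2S,3S)-3-(4-methoxybenzyloxy)butane-1,2,4-triol
Conditions: LiAlH4, AlCl3, Et2O/CH2Cl2, 0 °C to reflux
Reagents that add atoms: none
Why: Chloroalane reduces both esters and reductively opens the benzylidene acetal to the PMB ether; the C2 symmetry of 12 makes the direction of opening irrelevant.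

Step 11
Reactants: 13 (2S,3S)-3-(4-methoxybenzyloxy)butane-1,2,4-triol
Product: 14 (2S)-2-[(4S)-2,2-dimethyl-1,3-dioxolan-4-yl]-2-(4-methoxybenzyloxy)ethan-1-ol
Conditions: Me2C(OMe)2, TsOH·H2O (cat.), acetone, 0 °C to rt
Reagents that add atoms: 2,2-dimethoxypropane COC(C)(C)OC
Why: Thermodynamically controlled acetonide formation should prefer the five-membered dioxolane of the terminal 1,2-diol over the 1,3-dioxane, leaving one primary hydroxyl free.

Step 12
Reactants: 14 (2S)-2-[(4S)-2,2-dimethyl-1,3-dioxolan-4-yl]-2-(4-methoxybenzyloxy)ethan-1-ol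
Product: 15 (2R)-2-[(4S)-2,2-dimethyl-1,3-dioxolan-4-yl]-2-(4-methoxybenzyloxy)acetaldehyde
Conditions: Dess–Martin periodinane, CH2Cl2, 0 °C to rt
Reagents that add atoms: none
Why: Dess–Martin oxidation gives the α-alkoxy aldehyde (future C7) under near-neutral conditions that should not epimerise the future C8 centre.

Step 13
Reactants: 15 (2R)-2-[(4S)-2,2-dimethyl-1,3-dioxolan-4-yl]-2-(4-methoxybenzyloxy)acetaldehyde
Product: 16 methyl 4-[(4S)-2,2-dimethyl-1,3-dioxolan-4-yl]-3-hydroxy-4-(4-methoxybenzyloxy)-2-methylidenebutanoate (C3 epimers; C4 as in 15)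
Conditions: methyl acrylate (excess), DABCO (1 equiv), rt, several days
Reagents that add atoms: methyl acrylate C=CC(=O)OC
Why: The Morita–Baylis–Hillman reaction attaches C11–C13 to C7; the new carbinol centre forms as an epimer mixture that does not matter because C7 becomes sp2 in step 20.

Step 14
Reactants: 16 methyl 4-[(4S)-2,2-dimethyl-1,3-dioxolan-4-yl]-3-hydroxy-4-(4-methoxybenzyloxy)-2-methylidenebutanoate
Product: 17 methyl 3-(tert-butyldimethylsilyloxy)-4-[(4S)-2,2-dimethyl-1,3-dioxolan-4-yl]-4-(4-methoxybenzyloxy)-2-methylidenebutanoate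
Conditions: TBSOTf, 2,6-lutidine, CH2Cl2, −78 to 0 °C
Reagents that add atoms: tert-butyldimethylsilyl triflate CC(C)(C)[Si](C)(C)OS(=O)(=O)C(F)(F)F
Why: Silylation with the triflate protects the hindered allylic hydroxyl with a non-chelating group, so that only the α-OPMB oxygen can chelate in step 16.

Step 15
Reactants: 17 methyl 3-(tert-butyldimethylsilyloxy)-4-[(4S)-2,2-dimethyl-1,3-dioxolan-4-yl]-4-(4-methoxybenzyloxy)-2-methylidenebutanoate
Product: 19 methyl (4S)-3-(tert-butyldimethylsilyloxy)-4-(4-methoxybenzyloxy)-2-methylidene-5-oxopentanoate (fragment 2), via terminal diol 18 (not isolated)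
Conditions: H5IO6, EtOAc, rt
Reagents that add atoms: none
Why: Periodic acid hydrolyses the terminal acetonide and cleaves the liberated glycol (Malaprade cleavage) in one pot, unveiling the C9 aldehyde next to the PMB-bearing C8 centre.

**Union and endgame (steps 16–24)**

Step 16
Reactants: 10 fragment 1 (alkenyl iodide); 19 fragment 2 (aldehyde)
Product: 22 C9 alcohol of the C6–C13 seco-chain (C6-OTBS; C15-OTBDPS; C14 dioxolane; C9-OH; C8-OPMB; C7-OTBS; methyl 2-methylidene ester), via alkenyllithium 20 (not isolated), via alkenylmagnesium bromide 21 (not isolated)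
Conditions: 10, t-BuLi (2.05 equiv), Et2O, −78 °C; MgBr2·OEt2; then 19 premixed with MgBr2·OEt2 in CH2Cl2, −78 to −40 °C; aq. NH4Cl
Reagents that add atoms: none
Why: Iodine–lithium exchange and transmetalation keep the alkene geometry, and Cram-chelate-controlled 1,2-addition (magnesium bridging the aldehyde oxygen and the α-OPMB oxygen, attack anti to the C7 arm) should set C9 syn to C8, as in the target.

Step 17
Reactants: 22 C9 alcohol of the seco-chain
Product: 23 C9 acetate of the seco-chain
Conditions: Ac2O, pyridine, DMAP (cat.), CH2Cl2, rt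
Reagents that add atoms: acetic anhydride CC(=O)OC(C)=O
Why: DMAP-catalysed acetylation installs the final C9 acetate while the C8 oxygen is still blocked as its PMB ether, so no regiochemical question arises.

Step 18
Reactants: 23 C9 acetate of the seco-chain
Product: 24 C6,C7-diol (C6-OH; C7-OH; C9-OAc; C8-OPMB; C14 dioxolane; C15-OTBDPS)
Conditions: HF·pyridine, pyridine, THF, 0 °C to rt
Reagents that add atoms: none
Why: Buffered fluoride desilylation should remove the primary and the secondary TBS ether while the much more robust primary TBDPS ether, the acetate and the dioxolane persist.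

Step 19
Reactants: 24 C6,C7-diol
Product: 25 C6 enal with free C7 hydroxyl
Conditions: TEMPO (cat.), PhI(OAc)2, CH2Cl2, rt
Reagents that add atoms: none
Why: Oxoammonium (TEMPO) oxidation is selective for the primary allylic alcohol over the secondary one and should give the enal without isomerising the C4=C5 bond.

Step 20
Reactants: 25 C6 enal with free C7 hydroxyl
Product: 26 methyl (2Z,4S,5S,6E,10E)-5-acetoxy-2-(bromomethyl)-10-[(tert-butyldiphenylsilyloxy)methyl]-6-(1,3-dioxolan-2-yl)-4-(4-methoxybenzyloxy)-12-oxododeca-2,6,10-trienoate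
Conditions: NBS, Me2S, CH2Cl2, −20 °C to rt
Reagents that add atoms: N-bromosuccinimide O=C1CCC(=O)N1Br
Why: Corey–Kim-type activation of the Morita–Baylis–Hillman alcohol followed by SN2′ attack of bromide gives the conjugated (Z)-2-(bromomethyl)enoate and erases the C7 epimer mixture.

Step 21
Reactants: 26 bromo enal (acyclic C6–C13 chain)
Product: 29 ten-membered α-methylene lactone (6R,7S,8S,9S; C8-OPMB; C9-OAc; C14 dioxolane; C15-OTBDPS), via allylchromium dichloride 27 (not isolated), via hydroxy ester 28 (not isolated)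
Conditions: CrCl2 (10 equiv), DMF/THF, 0.003 M, slow addition of 26, rt; aq. NH4Cl; then PPTS (cat.), CH2Cl2, rt
Reagents that add atoms: none
Why: CrCl2 (divalent chromium) reduces the allylic C13–Br bond to the allylchromium 27 (trivalent chromium), which equilibrates through its σ/π forms and adds through C7 (SE2′) to the C6 aldehyde in a six-membered chair (Zimmerman–Traxler) array, after which the C6 alkoxide of 28 attacks the C12 methyl ester to give the lactone. This is an intramolecular Nozaki–Hiyama–Kishi (Barbier-type) 2-(alkoxycarbonyl)allylation, a reaction type known to close ten-membered germacranolide rings through this same bond. The carbocycle closes in a 10-exo-trig mode (C7 onto the C6 carbonyl) and the lactone in a 5-exo-trig mode (O6 onto C12). The C6/C7 anti relationship (trans-fused lactone) should follow from the chair in which both ring arms (C5 on the aldehyde, C8 on the allyl terminus) are pseudo-equatorial; the C7 face is set by the C8 stereocentre, whose hydrogen lies in the allyl plane to avoid allylic 1,3-strain with the substituents on C11, so that the C8–C9 bond stands anti to the forming bond and the OPMB group points outward, which corresponds to 7S and hence 6R. The step needs γ- over α-attack (inherent to allylchromium; α-attack would give a twelve-membered ring), chemoselectivity (C6 is the only free aldehyde because C14 is a dioxolane, and the C8 oxygen is an ether, not an ester, to disfavour 1,4-elimination of the allylmetal) and cyclisation over oligomerisation (high dilution, helped by the two cis alkenes that bring the chain ends together).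

Step 22
Reactants: 29 ten-membered α-methylene lactone
Product: 30 C8 alcohol of the lactone (C9-OAc; C14 dioxolane; C15-OTBDPS)
Conditions: DDQ, CH2Cl2/pH 7 buffer, 0 °C to rt
Reagents that add atoms: none
Why: Oxidative PMB cleavage with DDQ (hydride abstraction, hydrolysis of the oxocarbenium ion) is neutral and should leave the acetate, lactone, dioxolane and silyl ether intact.

Step 23
Reactants: 30 C8 alcohol of the lactone
Product: 31 C8 (S)-2-methylbutanoate of the lactone (C9-OAc; C14 dioxolane; C15-OTBDPS)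
Conditions: (S)-2-methylbutanoic anhydride, Et3N, DMAP (cat.), CH2Cl2, 0 °C to rt
Reagents that add atoms: (S)-2-methylbutanoic anhydride CC[C@H](C)C(=O)OC(=O)[C@@H](C)CC
Why: DMAP-catalysed acyl transfer from the anhydride (Steglich-type acylation) should esterify the C8 hydroxyl faster than the neighbouring acetate can migrate and, having no ketene pathway, without epimerising the acyl α-centre.

Step 24
Reactants: 31 C8 (S)-2-methylbutanoate of the lactone
Product: 32 target CNP0247637.6 [(6R,7S,8S,9S)-9-acetoxy-15-hydroxy-8-[(S)-2-methylbutanoyloxy]-14-oxo-germacra-1(10),4,11(13)-trien-12,6-olide with both ring alkenes cis in the ring]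
Conditions: aq. HF (48%)/MeCN (1:10), 0 °C to rt
Reagents that add atoms: water O
Why: Aqueous HF should cleave the primary TBDPS ether and hydrolyse the enal dioxolane (acetal hydrolysis via the allylic oxocarbenium ion) in one operation, under conditions that the two esters and the α-methylene lactone tolerate.

**Compound list**

1 | 2-butyne-1,4-diol | OCC#CCO | starting material
2 | 4-(tert-butyldiphenylsilyloxy)but-2-yn-1-ol | OCC#CCO[Si](c1ccccc1)(c1ccccc1)C(C)(C)C | intermediate
3 | cyclic sodium alkenylalanate (five-membered O–Al–C=C chelate; Al on the carbon bearing CH2OTBDPS) | [Na+].COCCO[Al-]1(OCCOC)OCC=C1CO[Si](c1ccccc1)(c1ccccc1)C(C)(C)C | intermediate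
4 | (Z)-4-(tert-butyldiphenylsilyloxy)-3-iodobut-2-en-1-ol | OC/C=C(\I)CO[Si](c1ccccc1)(c1ccccc1)C(C)(C)C | intermediate
5 | (Z)-1-(tert-butyldimethylsilyloxy)-4-(tert-butyldiphenylsilyloxy)-3-iodobut-2-ene | CC(C)(C)[Si](C)(C)OC/C=C(\I)CO[Si](c1ccccc1)(c1ccccc1)C(C)(C)C | intermediate
6 | ethyl (E)-6-(tert-butyldimethylsilyloxy)-4-[(tert-butyldiphenylsilyloxy)methyl]hex-4-enoate | CCOC(=O)CC/C(CO[Si](c1ccccc1)(c1ccccc1)C(C)(C)C)=C\CO[Si](C)(C)C(C)(C)C | intermediate
7 | (E)-6-(tert-butyldimethylsilyloxy)-4-[(tert-butyldiphenylsilyloxy)methyl]hex-4-enal | O=CCC/C(CO[Si](c1ccccc1)(c1ccccc1)C(C)(C)C)=C\CO[Si](C)(C)C(C)(C)C | intermediate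
8 | (2E,6E)-8-(tert-butyldimethylsilyloxy)-6-[(tert-butyldiphenylsilyloxy)methyl]octa-2,6-dienal | O=C/C=C/CC/C(CO[Si](c1ccccc1)(c1ccccc1)C(C)(C)C)=C\CO[Si](C)(C)C(C)(C)C | intermediate
9 | (2Z,6E)-8-(tert-butyldimethylsilyloxy)-6-[(tert-butyldiphenylsilyloxy)methyl]-2-iodoocta-2,6-dienal | O=C/C(I)=C/CC/C(CO[Si](c1ccccc1)(c1ccccc1)C(C)(C)C)=C\CO[Si](C)(C)C(C)(C)C | intermediate
10 | 2-[(1Z,5E)-7-(tert-butyldimethylsilyloxy)-5-[(tert-butyldiphenylsilyloxy)methyl]-1-iodohepta-1,5-dien-1-yl]-1,3-dioxolane (fragment 1) | I/C(C1OCCO1)=C\CC/C(CO[Si](c1ccccc1)(c1ccccc1)C(C)(C)C)=C\CO[Si](C)(C)C(C)(C)C | intermediate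
11 | dimethyl L-tartrate (2R,3R) | COC(=O)[C@H](O)[C@@H](O)C(=O)OC | starting material
12 | dimethyl (4R,5R)-2-(4-methoxyphenyl)-1,3-dioxolane-4,5-dicarboxylate | COC(=O)[C@@H]1OC(c2ccc(OC)cc2)O[C@H]1C(=O)OC | intermediate
13 | (2S,3S)-3-(4-methoxybenzyloxy)butane-1,2,4-triol | OC[C@H](OCc1ccc(OC)cc1)[C@@H](O)CO | intermediate
14 | (2S)-2-[(4S)-2,2-dimethyl-1,3-dioxolan-4-yl]-2-(4-methoxybenzyloxy)ethan-1-ol | OC[C@H](OCc1ccc(OC)cc1)[C@@H]1COC(C)(C)O1 | intermediate
15 | (2R)-2-[(4S)-2,2-dimethyl-1,3-dioxolan-4-yl]-2-(4-methoxybenzyloxy)acetaldehyde | O=C[C@H](OCc1ccc(OC)cc1)[C@@H]1COC(C)(C)O1 | intermediate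
16 | methyl 4-[(4S)-2,2-dimethyl-1,3-dioxolan-4-yl]-3-hydroxy-4-(4-methoxybenzyloxy)-2-methylidenebutanoate (C4 as in 15; C3 epimers) | C=C(C(=O)OC)C(O)[C@H](OCc1ccc(OC)cc1)[C@@H]1COC(C)(C)O1 | intermediate
17 | 3-O-TBS ether of 16 | C=C(C(=O)OC)C(O[Si](C)(C)C(C)(C)C)[C@H](OCc1ccc(OC)cc1)[C@@H]1COC(C)(C)O1 | intermediate
18 | methyl 3-(tert-butyldimethylsilyloxy)-5,6-dihydroxy-4-(4-methoxybenzyloxy)-2-methylidenehexanoate (terminal diol from 17) | C=C(C(=O)OC)C(O[Si](C)(C)C(C)(C)C)[C@H](OCc1ccc(OC)cc1)[C@@H](O)CO | intermediate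
19 | methyl (4S)-3-(tert-butyldimethylsilyloxy)-4-(4-methoxybenzyloxy)-2-methylidene-5-oxopentanoate (fragment 2; C3 epimers) | C=C(C(=O)OC)C(O[Si](C)(C)C(C)(C)C)[C@H](OCc1ccc(OC)cc1)C=O | intermediate
20 | alkenyllithium from 10 (Li in place of I; geometry retained) | [Li]/C(C1OCCO1)=C\CC/C(CO[Si](c1ccccc1)(c1ccccc1)C(C)(C)C)=C\CO[Si](C)(C)C(C)(C)C | intermediate
21 | alkenylmagnesium bromide from 20 | Br[Mg]/C(C1OCCO1)=C\CC/C(CO[Si](c1ccccc1)(c1ccccc1)C(C)(C)C)=C\CO[Si](C)(C)C(C)(C)C | intermediate
22 | seco-chain C9 alcohol: C12 methyl ester; C11=C13 methylene; C7-OTBS (epimers); C8-OPMB and C9-OH syn and configured as in the target; C10 carries the 1,3-dioxolan-2-yl group (C14); C2 cis to C9 across C1=C10; C3 cis to C6 across C4=C5; C15-OTBDPS; C6-OTBS | C=C(C(=O)OC)C(O[Si](C)(C)C(C)(C)C)[C@H](OCc1ccc(OC)cc1)[C@@H](O)/C(C1OCCO1)=C\CC/C(CO[Si](c1ccccc1)(c1ccccc1)C(C)(C)C)=C\CO[Si](C)(C)C(C)(C)C | intermediate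
23 | C9 acetate of 22 | C=C(C(=O)OC)C(O[Si](C)(C)C(C)(C)C)[C@H](OCc1ccc(OC)cc1)[C@@H](OC(C)=O)/C(C1OCCO1)=C\CC/C(CO[Si](c1ccccc1)(c1ccccc1)C(C)(C)C)=C\CO[Si](C)(C)C(C)(C)C | intermediate
24 | C6,C7-diol from 23 (both TBS groups removed; C7 epimers) | C=C(C(=O)OC)C(O)[C@H](OCc1ccc(OC)cc1)[C@@H](OC(C)=O)/C(C1OCCO1)=C\CC/C(CO[Si](c1ccccc1)(c1ccccc1)C(C)(C)C)=C\CO | intermediate
25 | C6 enal from 24 (C7-OH free; CHO cis to C3 across C4=C5) | C=C(C(=O)OC)C(O)[C@H](OCc1ccc(OC)cc1)[C@@H](OC(C)=O)/C(C1OCCO1)=C\CC/C(CO[Si](c1ccccc1)(c1ccccc1)C(C)(C)C)=C\C=O | intermediate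
26 | methyl (2Z,4S,5S,6E,10E)-5-acetoxy-2-(bromomethyl)-10-[(tert-butyldiphenylsilyloxy)methyl]-6-(1,3-dioxolan-2-yl)-4-(4-methoxybenzyloxy)-12-oxododeca-2,6,10-trienoate | BrC/C(C(=O)OC)=C\[C@H](OCc1ccc(OC)cc1)[C@@H](OC(C)=O)/C(C1OCCO1)=C\CC/C(CO[Si](c1ccccc1)(c1ccccc1)C(C)(C)C)=C\C=O | intermediate
27 | allylchromium dichloride from 26 (CrCl2 unit in place of Br at C13) | Cl[Cr](Cl)C/C(C(=O)OC)=C\[C@H](OCc1ccc(OC)cc1)[C@@H](OC(C)=O)/C(C1OCCO1)=C\CC/C(CO[Si](c1ccccc1)(c1ccccc1)C(C)(C)C)=C\C=O | intermediate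
28 | ten-membered hydroxy ester: methyl 2-(cyclodecadienyl)acrylate with 6R-OH, 7S, 8S-OPMB, 9S-OAc (target numbering); C14 dioxolane; C15-OTBDPS | C=C(C(=O)OC)[C@@H]1[C@H](OCc2ccc(OC)cc2)[C@@H](OC(C)=O)/C(C2OCCO2)=C\CC/C(CO[Si](c2ccccc2)(c2ccccc2)C(C)(C)C)=C\[C@H]1O | intermediate
29 | ten-membered α-methylene-γ-lactone (6R,7S,8S,9S): C8-OPMB; C9-OAc; C14 dioxolane; C15-OTBDPS | C=C1C(=O)O[C@@H]2/C=C(/CO[Si](c3ccccc3)(c3ccccc3)C(C)(C)C)CC/C=C(/C3OCCO3)[C@H](OC(C)=O)[C@@H](OCc3ccc(OC)cc3)[C@@H]12 | intermediate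
30 | C8 alcohol of 29 (spatial arrangement at C6–C9 unchanged) | C=C1C(=O)O[C@@H]2/C=C(/CO[Si](c3ccccc3)(c3ccccc3)C(C)(C)C)CC/C=C(/C3OCCO3)[C@H](OC(C)=O)[C@@H](O)[C@@H]12 | intermediate
31 | C8 (S)-2-methylbutanoate of 30 | C=C1C(=O)O[C@@H]2/C=C(/CO[Si](c3ccccc3)(c3ccccc3)C(C)(C)C)CC/C=C(/C3OCCO3)[C@H](OC(C)=O)[C@@H](OC(=O)[C@@H](C)CC)[C@@H]12 | intermediate
32 | CNP0247637.6 | C=C1C(=O)O[C@@H]2/C=C(/CO)CC/C=C(/C=O)[C@H](OC(C)=O)[C@@H](OC(=O)[C@@H](C)CC)[C@@H]12 | target

**Step count**

Total step count: 24. Longest linear sequence: 17 steps (steps 1–8, then 16–24); the fragment 2 branch is steps 9–15.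

**Steps most likely to fail**

Step 21 (key ring closure). The allylchromium may add through the other face of C7, the syn (cis-lactone) pathway may compete, or intermolecular allylation may outrun the ten-membered closure. The fallback sets out from 26 and returns at 29. The allylic bromide is converted with hexamethyldisilane and Pd(PPh3)4 into the allylsilane F1. Fluoride-triggered intramolecular Hosomi–Sakurai allylation (catalytic Bu4NF, THF, high dilution) runs through an open, metal-free transition state with a different facial bias. The resulting C6 alkoxide lactonises onto the methyl ester to give 29.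

Step 16 (fragment union). Chelation control may be lost, giving the C9 epimer, and the alkenylmetal may attack the acrylate ester of 19. The fallback sets out from 10 and 19 and returns at 22. The two are joined by the ester-tolerant NiCl2 (cat.)/CrCl2 coupling in DMSO, which should give 22 together with its C9 epimer F2. Both are oxidised with Dess–Martin periodinane to the enone F3. C9 is then set by reagent control in a Corey–Bakshi–Shibata reduction (2-methyl-CBS-oxazaborolidine, BH3·SMe2; the catalyst enantiomer is chosen to deliver the 9S alcohol), which gives 22.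

Step 20 (allylic bromination). The SN2′ bromination may erode the C4=C5 enal geometry, open the dioxolane, or give a bromide that decomposes before use. The fallback sets out from 25 and returns at 29. The C7 hydroxyl is acetylated (Ac2O, pyridine) to the Morita–Baylis–Hillman acetate F4. The ring is then closed by palladium-catalysed umpolung: Pd(PPh3)4 (cat.) and InI convert the acetate through a π-allylpalladium into an allylindium that adds to the C6 aldehyde at high dilution. Lactonisation then gives 29.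

**Further compounds**

F1 | step 21 | allylsilane: methyl (2Z,4S,5S,6E,10E)-5-acetoxy-10-[(tert-butyldiphenylsilyloxy)methyl]-6-(1,3-dioxolan-2-yl)-4-(4-methoxybenzyloxy)-12-oxo-2-[(trimethylsilyl)methyl]dodeca-2,6,10-trienoate | C[Si](C)(C)C/C(C(=O)OC)=C\[C@H](OCc1ccc(OC)cc1)[C@@H](OC(C)=O)/C(C1OCCO1)=C\CC/C(CO[Si](c1ccccc1)(c1ccccc1)C(C)(C)C)=C\C=O
F2 | step 16 | C9 epimer of 22 | C=C(C(=O)OC)C(O[Si](C)(C)C(C)(C)C)[C@H](OCc1ccc(OC)cc1)[C@H](O)/C(C1OCCO1)=C\CC/C(CO[Si](c1ccccc1)(c1ccccc1)C(C)(C)C)=C\CO[Si](C)(C)C(C)(C)C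
F3 | step 16 | C9 ketone (enone) of the seco-chain | C=C(C(=O)OC)C(O[Si](C)(C)C(C)(C)C)[C@H](OCc1ccc(OC)cc1)C(=O)/C(C1OCCO1)=C\CC/C(CO[Si](c1ccccc1)(c1ccccc1)C(C)(C)C)=C\CO[Si](C)(C)C(C)(C)C
F4 | step 20 | C7 acetate of 25 (Morita–Baylis–Hillman acetate) | C=C(C(=O)OC)C(OC(C)=O)[C@H](OCc1ccc(OC)cc1)[C@@H](OC(C)=O)/C(C1OCCO1)=C\CC/C(CO[Si](c1ccccc1)(c1ccccc1)C(C)(C)C)=C\C=O
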